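**Retrosynthetic overview**

1. Target 19 ⇒ bridged allylic ether 16. The allylic anisoate (C10–O, C8=C9) and the tertiary carbinol (C5–OH) are disconnected together: ring B (cycloheptene C1–C5–C6–C7–C8–C9–C10) is read as an opened 8-oxabicyclo[3.2.1]oct-2-ene with a C5–O–C8 bridge.
2. 16 ⇒ ynone 9 + a vinyl ether. The C5–O–C8 bridge is a carbonyl ylide, and its [3+2] cycloaddition makes C5–C6 and C7–C8 at once. Enabling feature: C5 and C8 stand 1,4 across the C6–C7 ethano unit, and a C5 ketone and a C8≡C9 alkyne are held γ,δ through quaternary C1, so the ketone oxygen closes the pyran ring O–C5–C1–C10–C9–C8.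
3. 9 ⇒ regiodefined cyclopentanone enolate + 1-bromobut-2-yne (C1 set anti to the C4 isopropyl). The enolate ⇒ (S)-limonene (the only purchased stereocenter, C4) by ozonolysis, aldol ring closure and Baeyer–Villiger excision of the formyl carbon.
4. Ring order: ring A (aldol) → pyran ring, oxolane bridge and ring B in the key step → oxygen bridge opened last. C1, C5 and C10 are all relayed from C4.

Key step: step 6

Remark on the chemistry: locants are daucane locants (C1 = ring-fusion C–CH3, C2/C3 = ring A CH2, C4 = CH–iPr, C5 = C–OH, C6/C7 = CH2CH2, C8 = C(CH3)=, C9 = CH=, C10 = CH–O). The C7 oxygen in 13–15 is a traceless activating group; its configuration is not controlled and is erased in step 9, so C7 is left undefined in those SMILES. tert-Butyldimethyl(vinyloxy)silane is taken as a purchasable reagent.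

**Route**

Step 1
Reactants: 1 (S)-(−)-limonene
Product: 2 (4S)-1-methyl-4-(propan-2-yl)cyclohex-1-ene
Conditions: H2 (1 atm, 1 equiv), RhCl(PPh3)3 (1 mol %), toluene, rt
Reagents that add atoms: none
Why: Homogeneous hydrogenation with RhCl(PPh3)3 should reduce the 1,1-disubstituted isopropenyl alkene much faster than the trisubstituted ring alkene (chemoselective alkene hydrogenation), leaving the C4 stereocenter untouched.

Step 2
Reactants: 2 (4S)-1-methyl-4-(propan-2-yl)cyclohex-1-ene
Product: 4 (3S)-6-oxo-3-(propan-2-yl)heptanal, via secondary ozonide 3 (not isolated)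
Conditions: O3, CH2Cl2, −78 °C; then PPh3, −78 °C to rt
Reagents that add atoms: ozone ([O-][O+]=O)
Why: Ozonolysis with reductive work-up cleaves the ring alkene to the 1,6-keto aldehyde; the stereocenter is β to the aldehyde and cannot epimerise.

Step 3
Reactants: 4 (3S)-6-oxo-3-(propan-2-yl)heptanal
Product: 5 (5R)-2-methyl-5-(propan-2-yl)cyclopent-1-ene-1-carbaldehyde
Conditions: piperidine (0.2 equiv), AcOH (0.2 equiv), benzene, reflux, Dean–Stark
Reagents that add atoms: none
Why: Amine-catalysed intramolecular aldol condensation (aldehyde enamine onto the methyl ketone, then dehydration) closes ring A as the tetrasubstituted enal; the C4 hydrogen is not vinylogously acidic, so the stereocenter should hold.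

Step 4
Reactants: 5 (5R)-2-methyl-5-(propan-2-yl)cyclopent-1-ene-1-carbaldehyde
Product: 6 (5R)-2-methyl-5-(propan-2-yl)cyclopent-1-en-1-yl formate
Conditions: 30% aq. H2O2 (2 equiv), bis(2-nitrophenyl) diselenide (2 mol %), CH2Cl2, rt
Reagents that add atoms: hydrogen peroxide (OO)
Why: Baeyer–Villiger oxidation of an α,β-unsaturated aldehyde with alkenyl migration (areneseleninic peracid catalysis) excises the formyl carbon as a formate and leaves oxygen on C5 with the enol double bond fixed toward C1.

Step 5
Reactants: 6 (5R)-2-methyl-5-(propan-2-yl)cyclopent-1-en-1-yl formate; 7 1-bromobut-2-yne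
Product: 9 (2R,5R)-2-(but-2-yn-1-yl)-2-methyl-5-(propan-2-yl)cyclopentan-1-one, via lithium enolate 8 (not isolated)
Conditions: MeLi (2.1 equiv), THF, 0 °C (6 added to MeLi); then DMPU, 7 (1.3 equiv), −78 to −30 °C
Reagents that add atoms: 1-bromobut-2-yne (CC#CCBr)
Why: Cleavage of the enol ester by MeLi gives the tetrasubstituted lithium enolate regiospecifically (no enolisation toward C4), and SN2 alkylation on the face opposite the C4 isopropyl group should set quaternary C1 (substrate-controlled enolate alkylation).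

Step 6
Reactants: 9 (2R,5R)-2-(but-2-yn-1-yl)-2-methyl-5-(propan-2-yl)cyclopentan-1-one; 10 tert-butyldimethyl(vinyloxy)silane
Product: 13 9-[(tert-butyldimethylsilyl)oxy]-5,8-dimethyl-2-(propan-2-yl)-11-oxatricyclo[6.2.1.0^{1,5}]undec-6-ene, via platinum-containing carbonyl ylide 11 (not isolated), via platinum carbene 12 (not isolated)
Conditions: PtCl2 (10 mol %), 10 (3 equiv), 4 Å MS, toluene, rt
Reagents that add atoms: tert-butyldimethyl(vinyloxy)silane (C=CO[Si](C)(C)C(C)(C)C)
Why: PtCl2 activates the alkyne and the C5 ketone oxygen adds 6-endo-dig to C8, giving the platinum-containing carbonyl ylide 11 (cyclic oxocarbenium at C5, alkenyl–platinum bond at C9); its stepwise polar [3+2] cycloaddition with 10 forms C5–C6 (enol ether CH2 onto the oxocarbenium) and then C7–C8 (alkenylplatinum carbon onto the silyloxocarbenium), and the resulting carbene 12 at C9 undergoes a 1,2-hydride shift from C10 to release the C9=C10 alkene and PtCl2. The closest known reaction type is the [3+2] cycloaddition of platinum- or tungsten-containing carbonyl ylides generated from γ,δ-ynones with vinyl ethers, which gives 8-oxabicyclo[3.2.1]oct-2-enes. Ring closures: the pyran ring by 6-endo-dig oxycyclisation, the oxolane ring O–C5–C6–C7–C8 by 5-exo-trig attack of C8 on the oxocarbenium, and by that same bond the seven-membered carbocycle (ring B) as the bridged ring of the cycloadduct. Stereocontrol: the enol ether attacks C5 on the face of the cyclopentylidene oxocarbenium opposite the flanking C4 isopropyl and C1 methyl groups, so the oxygen ends cis to both; C8 follows because the two-carbon bridge can only span C5 and C8 cis; C7 is not controlled and is erased in step 9. The step needs 6-endo rather than 5-exo oxygen attack, ring closure rather than silyl loss from the silyloxocarbenium, and the polarity-matched regiochemistry (oxygenated carbon bonded to C8); the quaternary C1 (no enolisation or furan exit, gem-disubstitution), the bulky silyl group and the excess of 10 are expected to secure these.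

Step 7
Reactants: 13 9-[(tert-butyldimethylsilyl)oxy]-5,8-dimethyl-2-(propan-2-yl)-11-oxatricyclo[6.2.1.0^{1,5}]undec-6-ene
Product: 14 5,8-dimethyl-2-(propan-2-yl)-11-oxatricyclo[6.2.1.0^{1,5}]undec-6-en-9-ol
Conditions: TBAF (1.5 equiv), THF, 0 °C to rt
Reagents that add atoms: none
Why: Fluoride-mediated silyl ether cleavage; the bridged allylic ether and the alkene are inert to TBAF.

Step 8
Reactants: 14 5,8-dimethyl-2-(propan-2-yl)-11-oxatricyclo[6.2.1.0^{1,5}]undec-6-en-9-ol
Product: 15 O-[5,8-dimethyl-2-(propan-2-yl)-11-oxatricyclo[6.2.1.0^{1,5}]undec-6-en-9-yl] 1H-imidazole-1-carbothioate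
Conditions: 1,1'-thiocarbonyldiimidazole (2 equiv), DMAP (0.2 equiv), 1,2-dichloroethane, 70 °C
Reagents that add atoms: 1,1'-thiocarbonyldiimidazole (S=C(n1ccnc1)n1ccnc1)
Why: Thioacylation of the secondary alcohol gives the radical precursor for a Barton–McCombie deoxygenation.

Step 9
Reactants: 15 O-[5,8-dimethyl-2-(propan-2-yl)-11-oxatricyclo[6.2.1.0^{1,5}]undec-6-en-9-yl] 1H-imidazole-1-carbothioate
Product: 16 5,8-dimethyl-2-(propan-2-yl)-11-oxatricyclo[6.2.1.0^{1,5}]undec-6-ene
Conditions: Bu3SnH (3 equiv, 0.5 M), AIBN (0.2 equiv), PhSeSePh (10 mol %), toluene, 80 °C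
Reagents that add atoms: none
Why: Barton–McCombie deoxygenation erases the auxiliary C7 oxygen and its stereocenter; benzeneselenol formed in situ should deliver hydrogen to the C7 radical faster than that radical can add to the C9=C10 bond (homoallyl/cyclopropylcarbinyl rearrangement).

Step 10
Reactants: 16 5,8-dimethyl-2-(propan-2-yl)-11-oxatricyclo[6.2.1.0^{1,5}]undec-6-ene; 17 4-methoxybenzoyl chloride
Product: 19 (3R,3aS,8S,8aR)-3a-hydroxy-6,8a-dimethyl-3-(propan-2-yl)-1,2,3,3a,4,5,8,8a-octahydroazulen-8-yl 4-methoxybenzoate, via dioxanylium triflate 18 (not isolated)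
Conditions: 17 (1.3 equiv), AgOTf (1.3 equiv), 2,6-di-tert-butyl-4-methylpyridine (1.5 equiv), CH2Cl2, −78 to −40 °C; then aq. NaHCO3, THF, 0 °C
Reagents that add atoms: 4-methoxybenzoyl chloride (COc1ccc(cc1)C(Cl)=O); water (O)
Why: Proposed new method: the acyl triflate formed from 17 and AgOTf acylates the bridging ether oxygen, the tertiary allylic C8–O bond ionises, and the carbonyl oxygen of the C5 ester so formed captures the C8–C9–C10 allyl cation at C10 through the six-membered 2-aryl-1,3-dioxan-2-ylium ion 18, so that the new C10–O bond must be cis to C5–O; aqueous hydrogencarbonate opens 18 through the orthoacid to the hydroxy ester with the acyl group on the less hindered secondary oxygen (any tertiary ester should equilibrate to it by 1,3-acyl shift on brief contact with Et3N), which unveils at once the C5 carbinol, the C8=C9 alkene and the C10 anisoate; the closest known reaction types are the cleavage of cyclic and bridged ethers by acyl triflates or acyl halide/Lewis acid and the Woodward–Prévost-type capture of a carbocation by a neighbouring ester via a dioxanylium ion.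

**Compound list**

1 | (S)-(−)-limonene, (4S)-1-methyl-4-(prop-1-en-2-yl)cyclohex-1-ene | CC1=CC[C@@H](C(C)=C)CC1 | starting material
2 | (4S)-1-methyl-4-(propan-2-yl)cyclohex-1-ene | CC1=CC[C@@H](C(C)C)CC1 | intermediate
3 | secondary ozonide of 2, (4S)-1-methyl-4-(propan-2-yl)-7,8,9-trioxabicyclo[4.2.1]nonane (bridgehead configuration not defined; not isolated) | CC12CC[C@H](C(C)C)CC(OO1)O2 | intermediate
4 | (3S)-6-oxo-3-(propan-2-yl)heptanal | O=CC[C@@H](C(C)C)CCC(C)=O | intermediate
5 | (5R)-2-methyl-5-(propan-2-yl)cyclopent-1-ene-1-carbaldehyde | O=CC1=C(C)CC[C@@H]1C(C)C | intermediate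
6 | (5R)-2-methyl-5-(propan-2-yl)cyclopent-1-en-1-yl formate | O=COC1=C(C)CC[C@@H]1C(C)C | intermediate
7 | 1-bromobut-2-yne | CC#CCBr | starting material
8 | lithium (5R)-2-methyl-5-(propan-2-yl)cyclopent-1-en-1-olate (not isolated) | [Li+].[O-]C1=C(C)CC[C@@H]1C(C)C | intermediate
9 | (2R,5R)-2-(but-2-yn-1-yl)-2-methyl-5-(propan-2-yl)cyclopentan-1-one (methyl cis to isopropyl) | O=C1[C@@H](C(C)C)CC[C@]1(C)CC#CC | intermediate
10 | tert-butyldimethyl(vinyloxy)silane | C=CO[Si](C)(C)C(C)(C)C | starting material
11 | platinum-containing carbonyl ylide: bicyclic 2H-pyran oxocarbenium (O+=C5) with a PtCl2 unit on C9 (not isolated) | CC1=C([Pt-](Cl)Cl)C[C@@]2(C)CC[C@H](C(C)C)C2=[O+]1 | intermediate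
12 | platinum carbene at C9 of the oxygen-bridged cycloadduct (not isolated) | CC(C)[C@H]1CC[C@]2(C)CC(=[Pt](Cl)Cl)[C@]3(C)C(O[Si](C)(C)C(C)(C)C)C[C@]12O3 | intermediate
13 | 9-[(tert-butyldimethylsilyl)oxy]-5,8-dimethyl-2-(propan-2-yl)-11-oxatricyclo[6.2.1.0^{1,5}]undec-6-ene; oxygen bridge, C1 methyl and C4 isopropyl all on one face of the cyclopentane | CC(C)[C@H]1CC[C@]2(C)C=C[C@]3(C)C(O[Si](C)(C)C(C)(C)C)C[C@]12O3 | intermediate
14 | 5,8-dimethyl-2-(propan-2-yl)-11-oxatricyclo[6.2.1.0^{1,5}]undec-6-en-9-ol (same ring configuration as 13) | CC(C)[C@H]1CC[C@]2(C)C=C[C@]3(C)C(O)C[C@]12O3 | intermediate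
15 | O-[5,8-dimethyl-2-(propan-2-yl)-11-oxatricyclo[6.2.1.0^{1,5}]undec-6-en-9-yl] 1H-imidazole-1-carbothioate | CC(C)[C@H]1CC[C@]2(C)C=C[C@]3(C)C(OC(=S)n4ccnc4)C[C@]12O3 | intermediate
16 | 5,8-dimethyl-2-(propan-2-yl)-11-oxatricyclo[6.2.1.0^{1,5}]undec-6-ene; C5–O–C8 bridge cis to the C1 methyl and the C4 isopropyl | CC(C)[C@H]1CC[C@]2(C)C=C[C@]3(C)CC[C@]12O3 | intermediate
17 | 4-methoxybenzoyl chloride | COc1ccc(cc1)C(Cl)=O | starting material
18 | 2-(4-methoxyphenyl)-1,3-dioxan-2-ylium triflate bridging O5 and O10 of the hydroazulene (not isolated) | CC(C)[C@H]1CC[C@]2(C)[C@@H]3C=C(C)CC[C@]12[O+]=C(c4ccc(OC)cc4)O3.[O-]S(=O)(=O)C(F)(F)F | intermediate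
19 | (3R,3aS,8S,8aR)-3a-hydroxy-6,8a-dimethyl-3-(propan-2-yl)-1,2,3,3a,4,5,8,8a-octahydroazulen-8-yl 4-methoxybenzoate | COc1ccc(C(=O)O[C@H]2C=C(C)CC[C@]3(O)[C@@H](C(C)C)CC[C@]23C)cc1 | target

**Step count and risks**

Total step count: 10. Longest linear sequence: 10 steps (1 → 19).

Steps most likely to fail:

1. Step 10 (Proposed new method). The allyl cation may lose a proton to a diene, or the acylating agent may attack the alkene, before the neighbouring ester closes onto C10; the orthoacid may also collapse toward the tertiary ester. Fallback with known reaction types, setting out from 16 and returning at 19: rhodium-catalysed hydroboration (catecholborane, RhCl(PPh3)3, THF; then NaOH, H2O2), which for cyclic allylic ethers places boron on the alkene carbon remote from the oxygen, should give the C10 alcohol F1. Dess–Martin periodinane gives the β-alkoxy ketone F2. DBU in CH2Cl2 opens the oxygen bridge by E1cB elimination to the hydroxy enone F3. Et2BOMe then NaBH4 (THF/MeOH, −78 °C; Narasaka–Prasad 1,2-reduction under chelation by the C5 hydroxyl) should give the cis-1,3-diol F4. Acylation of the secondary hydroxyl alone with 17, DMAP and pyridine gives 19.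

2. Step 6 (key step). Oxygen attack may go 5-exo instead of 6-endo, the silyloxocarbenium may lose its silyl group after the first C–C bond instead of ring-closing, the ylide may lose the C4 proton, or the enol ether may attack the wrong face. Fallback by a rhodium carbenoid route to a ketone-stabilised carbonyl ylide, setting out from 9 and returning at 13: RuCl3 (cat.)/NaIO4 (CCl4–MeCN–H2O) oxidises the alkyne to the 1,2-diketone F5. TsNHNH2 (1 equiv, MeOH) condenses at the less hindered acetyl carbonyl to the monotosylhydrazone F6. Et3N in CH2Cl2 gives the α-diazo ketone F7 (Bamford–Stevens-type). Rh2(OAc)4 (1 mol %) with 10 in benzene forms the six-membered carbonyl ylide from the carbenoid and the C5 ketone and traps it by [3+2] cycloaddition (same two bonds, same facial bias) as the C9 ketone F8. KHMDS and PhNTf2 give the enol triflate F9 (only C10 can enolise). Pd(OAc)2, PPh3, HCO2H and Et3N in DMF reduce the alkenyl triflate to 13.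

3. Step 9. The C7 radical may cyclise 3-exo onto C9 and reopen to the tertiary α-oxy radical at C8 (net 1,2-vinyl shift) before hydrogen transfer, rearranging the skeleton. Fallback without a C7 radical, setting out from 14 and returning at 16: NaH, CS2, then MeI gives the S-methyl xanthate F10. Heating in o-dichlorobenzene at 170 °C (Chugaev syn-elimination, possible only toward C6 because C8 carries no hydrogen) gives the diene F11. Diimide (potassium azodicarboxylate, AcOH, MeOH) should reduce the strained C6=C7 bond of the oxolene bridge and leave the C9=C10 bond, giving 16.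

**Further compounds**

F1 | step 10 | 5,8-dimethyl-2-(propan-2-yl)-11-oxatricyclo[6.2.1.0^{1,5}]undecan-6-ol (C10 configuration not defined) | CC(C)[C@H]1CC[C@]2(C)C(O)C[C@]3(C)CC[C@]12O3
F2 | step 10 | 5,8-dimethyl-2-(propan-2-yl)-11-oxatricyclo[6.2.1.0^{1,5}]undecan-6-one | CC(C)[C@H]1CC[C@]2(C)C(=O)C[C@]3(C)CC[C@]12O3
F3 | step 10 | (3R,3aS,8aS)-3a-hydroxy-6,8a-dimethyl-3-(propan-2-yl)-2,3,3a,4,5,8a-hexahydroazulen-8(1H)-one | CC(C)[C@H]1CC[C@]2(C)C(=O)C=C(C)CC[C@]12O
F4 | step 10 | (3R,3aS,8S,8aR)-6,8a-dimethyl-3-(propan-2-yl)-1,2,3,3a,4,5,8,8a-octahydroazulene-3a,8-diol | CC(C)[C@H]1CC[C@]2(C)[C@@H](O)C=C(C)CC[C@]12O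
F5 | step 6 | 1-[(1R,3R)-1-methyl-2-oxo-3-(propan-2-yl)cyclopentyl]butane-2,3-dione | O=C1[C@@H](C(C)C)CC[C@]1(C)CC(=O)C(C)=O
F6 | step 6 | 3-(4-methylbenzenesulfonyl)hydrazone of F5 | O=C1[C@@H](C(C)C)CC[C@]1(C)CC(=O)C(C)=NNS(=O)(=O)c1ccc(C)cc1
F7 | step 6 | 3-diazo-1-[(1R,3R)-1-methyl-2-oxo-3-(propan-2-yl)cyclopentyl]butan-2-one | O=C1[C@@H](C(C)C)CC[C@]1(C)CC(=O)C(C)=[N+]=[N-]
F8 | step 6 | 9-[(tert-butyldimethylsilyl)oxy]-5,8-dimethyl-2-(propan-2-yl)-11-oxatricyclo[6.2.1.0^{1,5}]undecan-7-one (C7 not defined) | CC(C)[C@H]1CC[C@]2(C)CC(=O)[C@]3(C)C(O[Si](C)(C)C(C)(C)C)C[C@]12O3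
F9 | step 6 | 9-[(tert-butyldimethylsilyl)oxy]-5,8-dimethyl-2-(propan-2-yl)-11-oxatricyclo[6.2.1.0^{1,5}]undec-6-en-7-yl trifluoromethanesulfonate | CC(C)[C@H]1CC[C@]2(C)C=C(OS(=O)(=O)C(F)(F)F)[C@]3(C)C(O[Si](C)(C)C(C)(C)C)C[C@]12O3
F10 | step 9 | O-[5,8-dimethyl-2-(propan-2-yl)-11-oxatricyclo[6.2.1.0^{1,5}]undec-6-en-9-yl] S-methyl carbonodithioate | CC(C)[C@H]1CC[C@]2(C)C=C[C@]3(C)C(OC(=S)SC)C[C@]12O3
F11 | step 9 | 5,8-dimethyl-2-(propan-2-yl)-11-oxatricyclo[6.2.1.0^{1,5}]undeca-6,9-diene | CC(C)[C@H]1CC[C@]2(C)C=C[C@]3(C)C=C[C@]12O3
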